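**Retrosynthetic overview**
1. Target 13 ⇒ 12 by hydrogenolysis of the two benzyl ethers (last step).
2. 12 ⇒ cis-flavan-4-ol 10 + acylphloroglucinol 4: the C4–aryl bond is made by a stereoinvertive, chiral-anion-directed dehydrative Friedel–Crafts arylation (proposed new step; sets C4 as 2,4-trans).
3. 10 ⇒ flavanone 9 (cis-selective reduction) ⇒ chromone 7 + boronic acid 8 (asymmetric conjugate arylation; sets C2).
4. 7 ⇒ acetophenone 5 (pyranone closure); 4 ⇒ acid chloride 2 + phloroglucinol 3 (Friedel–Crafts acylation), 2 ⇒ acid 1.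
5. Ring order: only the heterocycle (ring C) is built, in step 3, on the bought ring A; ring B is attached in step 4 and the phloroglucinol ring in step 6.

Assumption: 1, 3, 5 and 8 are taken as catalogue compounds, and the target is the (2R,4S)-2,4-trans isomer, as read from the SMILES.

**Step 1**
Reactants: 1 9-phenylnonanoic acid
Product: 2 9-phenylnonanoyl chloride
Conditions: (COCl)2 (1.3 equiv), DMF (cat.), CH2Cl2, 0 °C to rt; evaporate, use crude
Reagents that add atoms: oxalyl chloride, ClC(=O)C(Cl)=O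
Why: Acid chloride formation through the DMF-derived chloroiminium (Vilsmeier-type) catalyst is clean, and the gaseous co-products leave on evaporation.

**Step 2**
Reactants: 2 9-phenylnonanoyl chloride; 3 phloroglucinol
Product: 4 9-phenyl-1-(2,4,6-trihydroxyphenyl)nonan-1-one
Conditions: AlCl3 (3.5 equiv), 3 (1.5 equiv), PhNO2/CH2Cl2, 0 to 45 °C; then 1 M HCl, 0 °C
Reagents that add atoms: none
Why: Friedel–Crafts C-acylation of the very electron-rich triol far outpaces attack on the chain phenyl ring, and the AlCl3-chelated mono-ketone is deactivated toward a second acylation.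

**Step 3**
Reactants: 5 1-[4-(benzyloxy)-2-hydroxyphenyl]ethan-1-one
Product: 7 7-(benzyloxy)-4H-chromen-4-one, via enaminone 6 (not isolated)
Conditions: Me2NCH(OMe)2 (2 equiv), toluene, 95 °C; evaporate; then aq. HCl, CH2Cl2, 40 °C
Reagents that add atoms: N,N-dimethylformamide dimethyl acetal, COC(OC)N(C)C
Why: Condensation of the methyl ketone with the amide acetal gives the enaminone, and acid then drives intramolecular oxa-Michael addition of the phenol with loss of dimethylamine (enaminone–chromone cyclisation), closing ring C.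

**Step 4**
Reactants: 7 7-(benzyloxy)-4H-chromen-4-one; 8 [4-(benzyloxy)phenyl]boronic acid
Product: 9 (2R)-7-(benzyloxy)-2-[4-(benzyloxy)phenyl]-2,3-dihydro-4H-chromen-4-one
Conditions: Pd(OCOCF3)2 (5 mol%), (S)-t-BuPyOx (6 mol%), NH4PF6 (30 mol%), 8 (2 equiv), H2O (5 equiv), ClCH2CH2Cl, 60 °C; recrystallise (EtOH/EtOAc)
Reagents that add atoms: none
Why: Asymmetric conjugate addition of an arylboronic acid to a chromone with a cationic divalent palladium pyridine–oxazoline catalyst inserts C2=C3 into the aryl–Pd bond on one enantioface; the (S)-ligand gives (R)-β-aryl ketones from cyclic enones and by that analogy sets C2 as R, and water protonates the Pd enolate under non-basic conditions that do not open the flavanone.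

**Step 5**
Reactants: 9 (2R)-7-(benzyloxy)-2-[4-(benzyloxy)phenyl]-2,3-dihydro-4H-chromen-4-one
Product: 10 (2R,4R)-7-(benzyloxy)-2-[4-(benzyloxy)phenyl]-3,4-dihydro-2H-chromen-4-ol (2,4-cis)
Conditions: NaBH4 (1.5 equiv), THF/MeOH (4:1), −10 to 0 °C
Reagents that add atoms: none
Why: Borohydride reduction by axial hydride attack on the half-chair with the C2 aryl group equatorial gives the equatorial 4-OH (4R, 2,4-cis), and the cold, brief conditions with a protected 4'-oxygen avoid retro-oxa-Michael racemisation of C2.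

**Step 6**
Reactants: 10 (2R,4R)-7-(benzyloxy)-2-[4-(benzyloxy)phenyl]-3,4-dihydro-2H-chromen-4-ol; 4 9-phenyl-1-(2,4,6-trihydroxyphenyl)nonan-1-one
Product: 12 1-{3-[(2R,4S)-7-(benzyloxy)-2-[4-(benzyloxy)phenyl]-3,4-dihydro-2H-chromen-4-yl]-2,4,6-trihydroxyphenyl}-9-phenylnonan-1-one, via flavan-4-yl cation 11 (not isolated)
Conditions: (R)-3,3'-bis(2,4,6-triisopropylphenyl)-1,1'-binaphthyl-2,2'-diyl N-triflylphosphoramide (5 mol%), 4 (2 equiv), 5 Å MS, CH2Cl2/toluene (2:1), −40 to −20 °C; Et3N quench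
Reagents that add atoms: none
Why: Proposed new method: a stereoinvertive, chiral-counteranion-directed dehydrative Friedel–Crafts C4-arylation, in which the strong confined Brønsted acid ionises the C4–OH of 10 (stabilised by the ortho ring oxygen and the para benzyloxy group) to contact ion pair 11 whose anion and departing water still cover the face syn to the C2 aryl group, while the anion hydrogen-bonds a phenol of 4 and delivers its free ring carbon (the two are symmetry-equivalent) along the pseudo-axial path anti to the equatorial C2 aryl group, so substrate bias, ion-pair shielding and catalyst confinement should all favour the 4S (2,4-trans) product with C2 untouched; the closest known reaction types are achiral acid-promoted couplings of flavan-4-ols with phloroglucinols and chiral phosphoric acid-catalysed Friedel–Crafts additions of phenols to quinone methides and oxocarbenium ion pairs generated in the flask.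

**Step 7**
Reactants: 12 1-{3-[(2R,4S)-7-(benzyloxy)-2-[4-(benzyloxy)phenyl]-3,4-dihydro-2H-chromen-4-yl]-2,4,6-trihydroxyphenyl}-9-phenylnonan-1-one
Product: 13 1-{2,4,6-trihydroxy-3-[(2R,4S)-7-hydroxy-2-(4-hydroxyphenyl)-3,4-dihydro-2H-chromen-4-yl]phenyl}-9-phenylnonan-1-one
Conditions: H2 (1 atm), Pd/C (10 wt% Pd), EtOAc/MeOH (4:1), rt, stopped at full debenzylation
Reagents that add atoms: none
Why: Hydrogenolysis of aryl benzyl ethers is fast under neutral conditions that leave the hydrogen-bonded aryl ketone, the cyclic C2–O ether and the acid-labile C4–aryl bond intact, so neither stereocentre is disturbed.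

**Compound list**
1 | 9-phenylnonanoic acid | OC(=O)CCCCCCCCc1ccccc1 | starting material
2 | 9-phenylnonanoyl chloride | ClC(=O)CCCCCCCCc1ccccc1 | intermediate
3 | phloroglucinol (benzene-1,3,5-triol) | Oc1cc(O)cc(O)c1 | starting material
4 | 9-phenyl-1-(2,4,6-trihydroxyphenyl)nonan-1-one | O=C(CCCCCCCCc1ccccc1)c1c(O)cc(O)cc1O | intermediate
5 | 1-[4-(benzyloxy)-2-hydroxyphenyl]ethan-1-one | CC(=O)c1ccc(OCc2ccccc2)cc1O | starting material
6 | (E)-1-[4-(benzyloxy)-2-hydroxyphenyl]-3-(dimethylamino)prop-2-en-1-one (enaminone, not isolated) | CN(C)/C=C/C(=O)c1ccc(OCc2ccccc2)cc1O | intermediate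
7 | 7-(benzyloxy)-4H-chromen-4-one | O=c1ccoc2cc(OCc3ccccc3)ccc12 | intermediate
8 | [4-(benzyloxy)phenyl]boronic acid | OB(O)c1ccc(OCc2ccccc2)cc1 | starting material
9 | (2R)-7-(benzyloxy)-2-[4-(benzyloxy)phenyl]-2,3-dihydro-4H-chromen-4-one | O=C1C[C@H](c2ccc(OCc3ccccc3)cc2)Oc2cc(OCc3ccccc3)ccc21 | intermediate
10 | (2R,4R)-7-(benzyloxy)-2-[4-(benzyloxy)phenyl]-3,4-dihydro-2H-chromen-4-ol (2,4-cis) | O[C@@H]1C[C@H](c2ccc(OCc3ccccc3)cc2)Oc2cc(OCc3ccccc3)ccc21 | intermediate
11 | (2R)-7-(benzyloxy)-2-[4-(benzyloxy)phenyl]-3,4-dihydro-2H-chromen-4-ylium (flavan-4-yl cation, not isolated) | [CH+]1C[C@H](c2ccc(OCc3ccccc3)cc2)Oc2cc(OCc3ccccc3)ccc21 | intermediate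
12 | 1-{3-[(2R,4S)-7-(benzyloxy)-2-[4-(benzyloxy)phenyl]-3,4-dihydro-2H-chromen-4-yl]-2,4,6-trihydroxyphenyl}-9-phenylnonan-1-one (2,4-trans) | O=C(CCCCCCCCc1ccccc1)c1c(O)cc(O)c([C@H]2C[C@H](c3ccc(OCc4ccccc4)cc3)Oc3cc(OCc4ccccc4)ccc32)c1O | intermediate
13 | 1-{2,4,6-trihydroxy-3-[(2R,4S)-7-hydroxy-2-(4-hydroxyphenyl)-3,4-dihydro-2H-chromen-4-yl]phenyl}-9-phenylnonan-1-one (2,4-trans) | O=C(CCCCCCCCc1ccccc1)c1c(O)cc(O)c([C@H]2C[C@H](c3ccc(O)cc3)Oc3cc(O)ccc32)c1O | target

**Total step count:** 7
**Longest linear sequence:** 5 steps (5 → 7 → 9 → 10 → 12 → 13; steps 3 to 7)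

**Three steps most likely to fail**

Step 6 (the proposed new step). The risks are an insufficient trans:cis ratio, a mismatched catalyst antipode, second alkylation of the product and self-condensation of 10 through ring A. The fallback is known chemistry and replaces catalyst control by substrate control with separation and recycling. It sets out from 10 (with 4) and comes back at 12. Alcohol 10 and 4 (3 equiv) are treated with BF3·OEt2 (1.2 equiv) in CH2Cl2/1,4-dioxane at 0 °C. This classical Friedel–Crafts coupling through cation 11 gives 12 as the major, axial-attack product. The minor product is the 2,4-cis epimer 1-{3-[(2R,4R)-7-(benzyloxy)-2-[4-(benzyloxy)phenyl]-3,4-dihydro-2H-chromen-4-yl]-2,4,6-trihydroxyphenyl}-9-phenylnonan-1-one F4. The two are separated on silica, and F4 is resubjected to BF3·OEt2 with fresh 4, where reversible C4–aryl ionisation re-partitions it toward 12.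

Step 4. The electron-rich boronic acid and the donor-substituted chromone may give low conversion or eroded ee, and the sense of induction rests on analogy and must be confirmed by chiral HPLC and rotation. The fallback builds the flavanone racemically and sets both centres by kinetic resolution. It sets out from 5 and comes back at 10, bypassing steps 3 to 5. Claisen–Schmidt condensation of 5 with commercial 4-(benzyloxy)benzaldehyde (KOH, EtOH, rt) gives (E)-1-[4-(benzyloxy)-2-hydroxyphenyl]-3-[4-(benzyloxy)phenyl]prop-2-en-1-one F1. NaOAc in refluxing EtOH closes it by oxa-Michael addition to racemic 7-(benzyloxy)-2-[4-(benzyloxy)phenyl]-2,3-dihydro-4H-chromen-4-one F2. Asymmetric transfer hydrogenation with RuCl[(R,R)-TsDPEN](p-cymene) (1 mol%) and HCO2H/Et3N (5:2) in EtOAc, stopped near half conversion, reduces the (2R)-enantiomer to 10. The untouched (2S)-7-(benzyloxy)-2-[4-(benzyloxy)phenyl]-2,3-dihydro-4H-chromen-4-one F3 is separated on silica and re-racemised to F2 with NaOAc/EtOH for another pass.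

Step 7. The risks are hydrogenolytic opening of the benzylic C2–O bond, partial ketone reduction or stalled debenzylation of the polyphenol. The fallback changes the protecting group so that the end game is a fluoride deprotection. It sets out from 9 and comes back at 13. Hydrogenolysis of 9 (H2, Pd/C, EtOAc), where only a robust flavanone is exposed, gives (2R)-7-hydroxy-2-(4-hydroxyphenyl)-2,3-dihydro-4H-chromen-4-one F5. Silylation (i-Pr3SiCl, imidazole, DMF, 0 °C) gives (2R)-7-[(triisopropylsilyl)oxy]-2-{4-[(triisopropylsilyl)oxy]phenyl}-2,3-dihydro-4H-chromen-4-one F6. NaBH4 reduction as in step 5 gives (2R,4R)-7-[(triisopropylsilyl)oxy]-2-{4-[(triisopropylsilyl)oxy]phenyl}-3,4-dihydro-2H-chromen-4-ol F7. Coupling with 4 under whichever conditions prevailed for step 6 gives 1-{2,4,6-trihydroxy-3-[(2R,4S)-7-[(triisopropylsilyl)oxy]-2-{4-[(triisopropylsilyl)oxy]phenyl}-3,4-dihydro-2H-chromen-4-yl]phenyl}-9-phenylnonan-1-one F8. Bu4NF buffered with AcOH in THF at 0 °C then releases 13.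

**Further compounds**
F1 | step 4 | (E)-1-[4-(benzyloxy)-2-hydroxyphenyl]-3-[4-(benzyloxy)phenyl]prop-2-en-1-one | O=C(/C=C/c1ccc(OCc2ccccc2)cc1)c1ccc(OCc2ccccc2)cc1O
F2 | step 4 | racemic 7-(benzyloxy)-2-[4-(benzyloxy)phenyl]-2,3-dihydro-4H-chromen-4-one | O=C1CC(c2ccc(OCc3ccccc3)cc2)Oc2cc(OCc3ccccc3)ccc21
F3 | step 4 | (2S)-7-(benzyloxy)-2-[4-(benzyloxy)phenyl]-2,3-dihydro-4H-chromen-4-one | O=C1C[C@@H](c2ccc(OCc3ccccc3)cc2)Oc2cc(OCc3ccccc3)ccc21
F4 | step 6 | 1-{3-[(2R,4R)-7-(benzyloxy)-2-[4-(benzyloxy)phenyl]-3,4-dihydro-2H-chromen-4-yl]-2,4,6-trihydroxyphenyl}-9-phenylnonan-1-one (2,4-cis epimer of 12) | O=C(CCCCCCCCc1ccccc1)c1c(O)cc(O)c([C@@H]2C[C@H](c3ccc(OCc4ccccc4)cc3)Oc3cc(OCc4ccccc4)ccc32)c1O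
F5 | step 7 | (2R)-7-hydroxy-2-(4-hydroxyphenyl)-2,3-dihydro-4H-chromen-4-one | O=C1C[C@H](c2ccc(O)cc2)Oc2cc(O)ccc21
F6 | step 7 | (2R)-7-[(triisopropylsilyl)oxy]-2-{4-[(triisopropylsilyl)oxy]phenyl}-2,3-dihydro-4H-chromen-4-one | O=C1C[C@H](c2ccc(O[Si](C(C)C)(C(C)C)C(C)C)cc2)Oc2cc(O[Si](C(C)C)(C(C)C)C(C)C)ccc21
F7 | step 7 | (2R,4R)-7-[(triisopropylsilyl)oxy]-2-{4-[(triisopropylsilyl)oxy]phenyl}-3,4-dihydro-2H-chromen-4-ol | O[C@@H]1C[C@H](c2ccc(O[Si](C(C)C)(C(C)C)C(C)C)cc2)Oc2cc(O[Si](C(C)C)(C(C)C)C(C)C)ccc21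
F8 | step 7 | 1-{2,4,6-trihydroxy-3-[(2R,4S)-7-[(triisopropylsilyl)oxy]-2-{4-[(triisopropylsilyl)oxy]phenyl}-3,4-dihydro-2H-chromen-4-yl]phenyl}-9-phenylnonan-1-one | O=C(CCCCCCCCc1ccccc1)c1c(O)cc(O)c([C@H]2C[C@H](c3ccc(O[Si](C(C)C)(C(C)C)C(C)C)cc3)Oc3cc(O[Si](C(C)C)(C(C)C)C(C)C)ccc32)c1O
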